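**Retrosynthetic overview**
- Target ⇒ its tert-butyl ester; acidolysis is the only unmasking step and no phenol is protected.
- Key disconnection: the C2–O bond of the aryl-lactate unit ⇒ caffeic acid + an α-benzyl-α-diazo ester, joined by a catalytic asymmetric O–H insertion that also sets the (R) centre.
- α-Diazo ester ⇒ 2-vanillyl acetoacetate (deacylative diazo transfer) ⇒ vanillin + tert-butyl acetoacetate (Knoevenagel condensation/hydrogenation).
- No ring is formed; both benzene rings come from vanillin and caffeic acid.

The spiro phosphoric acid is used as the enantiomer that delivers the (R)-ester; the sense of induction is to be established in a pilot run.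

**Route**

Step 1
Reactants: 1 vanillin (4-hydroxy-3-methoxybenzaldehyde); 2 tert-butyl acetoacetate (tert-butyl 3-oxobutanoate)
Product: 4 tert-butyl 2-(4-hydroxy-3-methoxybenzyl)-3-oxobutanoate (racemic), via Knoevenagel alkylidene 3 (not isolated)
Conditions: piperidine (10 mol%), AcOH (10 mol%), 4 Å MS, iPrOH, 50 °C; then 10% Pd/C, H2 (1 atm), rt
Reagents that add atoms: none
Why: Knoevenagel condensation gives the electron-poor alkylidene 3, whose C=C bond is hydrogenated over Pd/C far faster than the ketone, the arene or the tert-butyl ester (one-pot reductive alkylation of a β-keto ester); the new stereocenter is racemic and is erased in step 2.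

Step 2
Reactants: 4 tert-butyl 2-(4-hydroxy-3-methoxybenzyl)-3-oxobutanoate
Product: 5 tert-butyl 2-diazo-3-(4-hydroxy-3-methoxyphenyl)propanoate
Conditions: 4-acetamidobenzenesulfonyl azide (1.3 equiv), DBU (2.2 equiv), MeCN, 0 °C to rt
Reagents that add atoms: 4-acetamidobenzenesulfonyl azide (p-ABSA), CC(=O)Nc1ccc(cc1)S(=O)(=O)N=[N+]=[N-]
Why: Regitz deacylative diazo transfer, in which the carbon enolate of the β-keto ester attacks the terminal azide nitrogen and the adduct fragments with transfer of the acetyl group to the sulfonamide nitrogen; the extra DBU covers the phenol, which is a poor partner for the azide, and the racemic center disappears.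

Step 3
Reactants: 5 tert-butyl 2-diazo-3-(4-hydroxy-3-methoxyphenyl)propanoate; 6 caffeic acid ((2E)-3-(3,4-dihydroxyphenyl)prop-2-enoic acid, 1.5 equiv)
Product: 8 tert-butyl (2R)-2-{[(2E)-3-(3,4-dihydroxyphenyl)prop-2-enoyl]oxy}-3-(4-hydroxy-3-methoxyphenyl)propanoate, via enol tautomer 7 (not isolated)
Conditions: Rh2(O2CCPh3)4 (1 mol%), the appropriate enantiomer of 6,6′-bis(2,4,6-triisopropylphenyl)-1,1′-spirobiindane-7,7′-diyl hydrogen phosphate (5 mol%), 4 Å MS, EtOAc (0.03 M), 0 °C, 5 added over 3 h
Reagents that add atoms: none
Why: Proposed new method: enantioselective insertion of an α-benzyl-α-diazo ester into the O–H bond of an unprotected phenolic carboxylic acid, co-catalysed by a bulky achiral dirhodium tetracarboxylate and a chiral spiro phosphoric acid; divalent rhodium turns 5 into an electrophilic carbene whose 1,2-hydride shift to tert-butyl ferulate is held back by the triphenylacetate ligands, the low temperature and the slow addition; the carboxyl group of 6 (about five pKa units more acidic than any of the three phenolic O–H groups present, and able to add through its carbonyl oxygen with internal proton relay) is expected to trap the carbene carbon and give the free enol 7; the chiral phosphoric acid then shuttles the proton to one face of the enol carbon, which forms the C2–O bond and sets the (R) stereocenter in the same event; the closest known reactions are the same catalyst pair in asymmetric O–H insertion of water into α-alkyl-α-diazo esters and rhodium/chiral-base-catalysed insertion of carboxylic acids into α-diazo ketones, neither shown for a carboxylic acid with an α-alkyl diazo ester or with free phenols.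

Step 4
Reactants: 8 tert-butyl (2R)-2-{[(2E)-3-(3,4-dihydroxyphenyl)prop-2-enoyl]oxy}-3-(4-hydroxy-3-methoxyphenyl)propanoate
Product: 9 clinopodic acid B, (2R)-2-{[(2E)-3-(3,4-dihydroxyphenyl)prop-2-enoyl]oxy}-3-(4-hydroxy-3-methoxyphenyl)propanoic acid
Conditions: TFA/CH2Cl2 (1:3), 0 °C to rt, 2 h, N2 sweep, dark
Reagents that add atoms: none
Why: Acidolysis of the tert-butyl ester by the AAL1 pathway (tert-butyl cation lost as isobutene) frees the acid without touching the secondary caffeate ester, the (E)-alkene or the stereocenter, which does not enolise under acid.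

**Compound list**
1 | vanillin (4-hydroxy-3-methoxybenzaldehyde) | COc1cc(C=O)ccc1O | starting material
2 | tert-butyl acetoacetate | CC(=O)CC(=O)OC(C)(C)C | starting material
3 | tert-butyl 2-(4-hydroxy-3-methoxybenzylidene)-3-oxobutanoate (Knoevenagel alkylidene, E/Z mixture) | CC(=O)C(=Cc1ccc(O)c(OC)c1)C(=O)OC(C)(C)C | intermediate
4 | tert-butyl 2-(4-hydroxy-3-methoxybenzyl)-3-oxobutanoate (racemic) | CC(=O)C(Cc1ccc(O)c(OC)c1)C(=O)OC(C)(C)C | intermediate
5 | tert-butyl 2-diazo-3-(4-hydroxy-3-methoxyphenyl)propanoate | COc1cc(CC(=[N+]=[N-])C(=O)OC(C)(C)C)ccc1O | intermediate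
6 | caffeic acid, (2E)-3-(3,4-dihydroxyphenyl)prop-2-enoic acid | OC(=O)/C=C/c1ccc(O)c(O)c1 | starting material
7 | enol tautomer of 8: 1-tert-butoxy-1-hydroxy-3-(4-hydroxy-3-methoxyphenyl)prop-1-en-2-yl (2E)-3-(3,4-dihydroxyphenyl)prop-2-enoate (enol geometry not defined) | COc1cc(CC(OC(=O)/C=C/c2ccc(O)c(O)c2)=C(O)OC(C)(C)C)ccc1O | intermediate
8 | tert-butyl (2R)-2-{[(2E)-3-(3,4-dihydroxyphenyl)prop-2-enoyl]oxy}-3-(4-hydroxy-3-methoxyphenyl)propanoate | COc1cc(C[C@@H](OC(=O)/C=C/c2ccc(O)c(O)c2)C(=O)OC(C)(C)C)ccc1O | intermediate
9 | clinopodic acid B, (2R)-2-{[(2E)-3-(3,4-dihydroxyphenyl)prop-2-enoyl]oxy}-3-(4-hydroxy-3-methoxyphenyl)propanoic acid | COc1cc(C[C@@H](OC(=O)/C=C/c2ccc(O)c(O)c2)C(=O)O)ccc1O | target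

**Step count**
Total steps: 4. Longest linear sequence: 4 (1 → 4 → 5 → 8 → 9); caffeic acid 6 enters in step 3.

**Steps most likely to fail and their fallbacks**

First, step 3, the new insertion. The risks are 1,2-hydride shift to tert-butyl ferulate, competing insertion into phenolic O–H bonds, the limited solubility of 6 in ethyl acetate at 0 °C, and insufficient enantioselectivity. The fallback uses known chemistry, sets out from 5 and comes back at 8. The known asymmetric insertion of water into α-alkyl-α-diazo esters is run with the same Rh2(O2CCPh3)4/spiro phosphoric acid pair in water-saturated CHCl3, using the enantiomer of the acid that gives the (S)-alcohol. This turns 5 into tert-butyl (2S)-2-hydroxy-3-(4-hydroxy-3-methoxyphenyl)propanoate F1. Mitsunobu esterification of F1 with unprotected 6 (PPh3, diisopropyl azodicarboxylate, THF, 0 °C to rt) then makes the same C–O bond by SN2 displacement with inversion and gives 8 in the (R) configuration. The carboxylic acid is the only partner acidic enough to be alkylated quickly, so the phenols stay free.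

Second, step 2. The risks are that the phenoxide consumes base or azide, that diazo transfer occurs on the electron-rich ring, or that deacetylation is incomplete. The fallback sets out from 4 and comes back at 5. Deacetylative nitrosation of 4 (isoamyl nitrite, NaOEt, EtOH, 0 °C; the acetyl group leaves as ethyl acetate) gives tert-butyl 2-(hydroxyimino)-3-(4-hydroxy-3-methoxyphenyl)propanoate F2. Reduction with Zn in AcOH gives racemic tert-butyl 2-amino-3-(4-hydroxy-3-methoxyphenyl)propanoate F3. Diazotisation of F3 (isoamyl nitrite, catalytic AcOH, CHCl3, reflux) returns 5 without any sulfonyl azide.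

Third, step 1. The risks are a sluggish Knoevenagel condensation of the phenolic aldehyde, Michael bis-adduct formation, and hydrogenation of unreacted vanillin. The fallback sets out from 1 and comes back at 4. Reduction with NaBH4 (MeOH, 0 °C) gives vanillyl alcohol (4-(hydroxymethyl)-2-methoxyphenol) F4. Heating F4 with 2 in water at 80 °C dehydrates it to the para-quinone methide 2-methoxy-4-methylidenecyclohexa-2,5-dien-1-one F5. Conjugate addition of the enol of 2 to F5 (dehydrative benzylation of a 1,3-dicarbonyl compound) gives 4 with no condensation or hydrogenation.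

**Further compounds**
F1 | step 3 | tert-butyl (2S)-2-hydroxy-3-(4-hydroxy-3-methoxyphenyl)propanoate | COc1cc(C[C@H](O)C(=O)OC(C)(C)C)ccc1O
F2 | step 2 | tert-butyl 2-(hydroxyimino)-3-(4-hydroxy-3-methoxyphenyl)propanoate | COc1cc(CC(=NO)C(=O)OC(C)(C)C)ccc1O
F3 | step 2 | tert-butyl 2-amino-3-(4-hydroxy-3-methoxyphenyl)propanoate (racemic) | COc1cc(CC(N)C(=O)OC(C)(C)C)ccc1O
F4 | step 1 | vanillyl alcohol, 4-(hydroxymethyl)-2-methoxyphenol | COc1cc(CO)ccc1O
F5 | step 1 | 2-methoxy-4-methylidenecyclohexa-2,5-dien-1-one (para-quinone methide) | COC1=CC(=C)C=CC1=O
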